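The earlier runs and the new flask were computed for an exercise; scatter was added.

1. The easy step: set the readings against the logarithm of elapsed time, in powers of ten.

common to all: starting material 1.5 M; coupling partner 1.42 M; free catalyst 1.5 mM

| flask | scavenger | remark | time |
|---|---|---|---|
| zeta | 0.58 M | run made earlier |  |
| alpha | 0.87 M | run made earlier |  |
| north-west | 0.450 M |  | 30 min |
| west | 0.590 M |  | 30 min |

| run | time / min | starting material / % | product / % |
|---|---|---|---|
| zeta | 3.00 | 82.4 | 18.2 |
| zeta | 6.00 | 79.0 | 21.2 |
| zeta | 10.0 | 78.0 | 23.2 |
| zeta | 12.0 | 75.2 | 24.7 |
| zeta | 15.0 | 76.0 | 25.4 |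
| zeta | 20.0 | 74.5 | 25.9 |
| alpha | 1.00 | 86.5 | 14.2 |
| alpha | 3.00 | 81.6 | 15.7 |
| alpha | 6.00 | 77.6 | 21.8 |
| alpha | 10.0 | 77.2 | 22.5 |
| alpha | 12.0 | 78.1 | 23.2 |
| alpha | 15.0 | 76.2 | 24.0 |
| alpha | 20.0 | 73.6 | 23.7 |

(standard deviation of a reading: 1 percentage point)

1. part of the starting material that has reacted at the end, north-west
2. part of the starting material that has reacted at the end, west
3. what raising the concentration of scavenger from its lowest to its highest value here does to the part of the starting material that has reacted (changes below 5 percentage points count as none) (no change / it falls / it rises)

- what was read earlier has a scatter of 1 percentage point, one standard deviation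

2. In both runs the gains shrink as time grows, so a straight line in time does not fit them. In the alpha run, between 1.00 min and 20.0 min, the fall of the starting material gives 9.9 percentage points per decade of time, and the rise of the product gives 7.3 points.

3. Their mean is the decade gain, the points of conversion won each time elapsed time grows by one power of ten: 8.6 points.

4. From 20.0 min to 30 min is 0.176 decade. The runs differ in [scavenger], yet at 20.0 min the reacted part reads 25.5% in the zeta run and 26.4% in the alpha run, so their means serve as the base.

5. Way one, the starting-material column with its own slope, reaches 27.7%. Way two, the product column with its own slope, reaches 26.1%. The gap of 1.6 points stands beside a scatter of 1 point per reading, so neither column is caught cheating, and this reckoning takes the middle, 26.9%.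

6. Assuming one scavenger per reacted starting material, north-west needs 0.403 M of its 0.450 M, so in this reckoning scavenger lasts to the end of north-west. With the zeta and alpha runs reading alike, this reckoning expects the same conversion in north-west and west.

7. The forecast gives 27% for north-west (24.5% to 30%), 27% for west (24.5% to 30%), and no change. It closes: “So scavenger has no effect across this range.”

8. The flasks give 26.8% in north-west and 26.8% in west, a change of 0.0053 points, which counts as no change.

    starting material + free catalyst ⇌ catalyst intermediate A (K = 1.70 M⁻¹, k = 22.0 M⁻¹ s⁻¹)
    scavenger + released group → scavenged by-product (k = 0.800 M⁻¹ s⁻¹)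
    starting material + released group ⇌ idle adduct, settled at all times (K = 0.310 M⁻¹)
    catalyst intermediate B → released group + catalyst intermediate C (k = 260 s⁻¹)
    catalyst intermediate C ⇌ free catalyst + product (K = 14.0 M, k = 1200 s⁻¹)
    coupling partner + catalyst intermediate A ⇌ catalyst intermediate B (K = 3.80 M⁻¹, k = 22.0 M⁻¹ s⁻¹)
    2 free catalyst → spent catalyst (k = 260 M⁻¹ s⁻¹)

9. At 30.0 min north-west holds 99.8% of its catalyst as spent catalyst. That loss goes with the square of [free catalyst], so with the other charges fixed, charge and time enter as their product, and a decade of charge counts as a decade of time. A neighbouring flask, the same as north-west otherwise, carries 0.0060 M of free catalyst, a factor of 4.00 over north-west, so the decade gain reckons 32.0% for it. That flask gives 31.6%.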